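**Retrosynthetic overview**

- Numbering: side chain C1′ (ArCH2) to C11′ (bears the ring); oxolane O1, C2 (CMe2), C3 (CHOH), C4 (CH2), C5 (CH bonded to C11′).
- Disconnections: hydroquinone from the quinone from the dimethyl ether; C1′–C2′ by coupling an alkenylalane (carboalumination of a terminal alkyne) with a benzylic chloride; C4′–C5′ by asymmetric propargylation of an enal; the C5′–C11′ chain with both E-alkenes comes from geraniol.
- Oxolane: O1–C5 and C2–C3 are made together by a catalytic asymmetric (3+2) annulation of acetone with a racemic alkenylcyclopropane-1,1-diester; C3 is then taken from C(CO2Me)2 to C=O and reduced to the 3S alcohol.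
- Enabling feature: O1–C2(CH3)2 of the oxolane is an intact acetone unit; C5 is allylic to the C10′=C11′ alkene (stabilised cation) and C3, two atoms away, can carry a malonate anion, so C5–C4–C3 is a 1,3-dipole stored in a cyclopropane.
- Ring order: the oxolane is the only ring formed (step 6); the arene is brought in intact (steps 14–18) and the hydroquinone is unmasked last.

Key step: step 6

Assumption: the absolute sense of induction in steps 6 and 13 is assigned by analogy with related substrates; if it proves opposite, the mirror-image ligand or acid is used with no other change.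

**Route**

Step 1
Reactants: 1 geraniol
Product: 2 geranyl triisopropylsilyl ether
Conditions: i-Pr3SiCl, imidazole, DMF, 0 °C to rt
Reagents that add atoms: chlorotriisopropylsilane, CC(C)[Si](Cl)(C(C)C)C(C)C
Why: Imidazole-promoted silylation of the primary allylic alcohol should be clean, and the triisopropylsilyl group is chosen to survive hydroxide (step 7) and aqueous acid (step 8).

Step 2
Reactants: 2 geranyl triisopropylsilyl ether
Product: 3 (2E,6E)-2,6-dimethyl-8-[(triisopropylsilyl)oxy]octa-2,6-dien-1-ol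
Conditions: SeO2 (0.3 equiv), t-BuOOH (3 equiv), salicylic acid (cat.), CH2Cl2, rt
Reagents that add atoms: tert-butyl hydroperoxide, CC(C)(C)OO (oxygen relayed by selenium dioxide, O=[Se]=O)
Why: Riley allylic oxidation (ene reaction then 2,3-sigmatropic shift) should hydroxylate the E-methyl group of the terminal trisubstituted alkene, the sigmatropic step fixing the E geometry.

Step 3
Reactants: 3 (2E,6E)-2,6-dimethyl-8-[(triisopropylsilyl)oxy]octa-2,6-dien-1-ol
Product: 4 (2E,6E)-2,6-dimethyl-8-[(triisopropylsilyl)oxy]octa-2,6-dienal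
Conditions: MnO2 (excess), CH2Cl2, rt
Reagents that add atoms: none
Why: MnO2 oxidation is selective for allylic alcohols and should give the E-enal without touching the silyl ether.

Step 4
Reactants: 4 (2E,6E)-2,6-dimethyl-8-[(triisopropylsilyl)oxy]octa-2,6-dienal; 5 methyltriphenylphosphonium bromide
Product: 6 triisopropyl{[(2E,6E)-3,7-dimethylnona-2,6,8-trien-1-yl]oxy}silane
Conditions: 5, KOt-Bu, THF, 0 °C; then 4, −78 °C to rt
Reagents that add atoms: none
Why: Wittig methylenation of the enal should give the conjugated diene terminus with the E trisubstituted alkene unchanged.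

Step 5
Reactants: 6 triisopropyl{[(2E,6E)-3,7-dimethylnona-2,6,8-trien-1-yl]oxy}silane; 7 dimethyl diazomalonate
Product: 8 racemic dimethyl 2-[(2E,6E)-6-methyl-8-(triisopropylsilyloxy)octa-2,6-dien-2-yl]cyclopropane-1,1-dicarboxylate
Conditions: Rh2(esp)2 (0.5 mol%; esp = α,α,α′,α′-tetramethyl-1,3-benzenedipropionate), CH2Cl2, 0 °C to rt, slow addition of 7
Reagents that add atoms: none
Why: Rhodium-carbenoid cyclopropanation with a diazomalonate should occur at the monosubstituted terminus of the diene (least hindered π bond) and not at the trisubstituted alkenes, and the new stereocentre is deliberately formed as a racemate.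

Step 6
Reactants: 8 racemic dimethyl 2-[(2E,6E)-6-methyl-8-(triisopropylsilyloxy)octa-2,6-dien-2-yl]cyclopropane-1,1-dicarboxylate; 9 acetone
Product: 11 dimethyl (5S)-2,2-dimethyl-5-[(2E,6E)-6-methyl-8-(triisopropylsilyloxy)octa-2,6-dien-2-yl]oxolane-3,3-dicarboxylate, via oxocarbenium malonate ion pair 10 (not isolated)
Conditions: MgI2 (10 mol%), (R,R)-4-chloro-t-Bu-pybox (12 mol%), acetone (10 equiv), CCl4, 4 Å MS, rt
Reagents that add atoms: none
Why: Proposed new method: the pybox–MgI2 Lewis acid chelates the geminal diester of 8 and weakens the cyclopropane bond between the diester carbon and the alkenyl-bearing carbon, whose positive charge is spread over the adjacent trisubstituted alkene; the carbonyl oxygen of acetone opens this bond with inversion (new O1–C5 bond) to give ion pair 10, whose malonate carbon then adds to the oxocarbenium carbon (new C3–C2 bond). The closest known reaction type is the Lewis acid-catalysed (3+2) annulation of donor–acceptor cyclopropane-1,1-diesters with aldehydes, including its dynamic kinetic asymmetric form with pybox–MgI2, and Lewis acid-mediated annulations of such cyclopropanes with ketones; new here is the combination of an alkenyl donor, a simple ketone and asymmetric catalysis. The oxolane closes by C–C bond formation, an aldol-type attack of the enolate on the C=O+ unit (formally 5-endo-trig at the oxocarbenium, the usual mode of these annulations). The only new stereocentre, C5, is set by the chiral catalyst, which consumes one cyclopropane enantiomer faster while the other racemises through reversible ring opening to the allyl cation (or allyl iodide) and enolate, so both enantiomers of 8 funnel into the 5S product; acetone is symmetrical, so no second centre arises. The step needs attack at the proximal allyl terminus (five-membered ring) rather than the distal one (seven-membered ring) and retention of the E-alkene, which ring size and the tight ion-pair pathway should secure, while the isolated alkene and the silyl ether are spectators.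

Step 7
Reactants: 11 dimethyl (5S)-2,2-dimethyl-5-[(2E,6E)-6-methyl-8-(triisopropylsilyloxy)octa-2,6-dien-2-yl]oxolane-3,3-dicarboxylate
Product: 12 (5S)-2,2-dimethyl-5-[(2E,6E)-6-methyl-8-(triisopropylsilyloxy)octa-2,6-dien-2-yl]oxolane-3,3-dicarboxylic acid
Conditions: LiOH·H2O (10 equiv), THF/MeOH/H2O, 60 °C; then 1 M HCl, 0 °C, to pH 3
Reagents that add atoms: lithium hydroxide, [Li+].[OH-]
Why: Saponification of the geminal diester with excess hydroxide should give the malonic acid without touching any stereocentre.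

Step 8
Reactants: 12 (5S)-2,2-dimethyl-5-[(2E,6E)-6-methyl-8-(triisopropylsilyloxy)octa-2,6-dien-2-yl]oxolane-3,3-dicarboxylic acid
Product: 15 (5S)-2,2-dimethyl-5-[(2E,6E)-6-methyl-8-(triisopropylsilyloxy)octa-2,6-dien-2-yl]oxolan-3-one, via bis(acyl azide) 13 (not isolated), via geminal diisocyanate 14 (not isolated)
Conditions: (PhO)2P(O)N3 (2.4 equiv), Et3N, PhMe, 0 °C to rt, then 90 °C; then 2 M aq HCl/THF, rt
Reagents that add atoms: water, O
Why: Double Curtius rearrangement of the malonic acid gives the geminal diisocyanate, whose acidic hydrolysis releases the ketone (a classical malonic acid to ketone degradation that avoids a carbocation at C3), and C5 is not epimerisable under these conditions.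

Step 9
Reactants: 15 (5S)-2,2-dimethyl-5-[(2E,6E)-6-methyl-8-(triisopropylsilyloxy)octa-2,6-dien-2-yl]oxolan-3-one
Product: 16 (3S,5S)-2,2-dimethyl-5-[(2E,6E)-6-methyl-8-(triisopropylsilyloxy)octa-2,6-dien-2-yl]oxolan-3-ol
Conditions: (R)-Me-CBS oxazaborolidine (20 mol%), catecholborane, PhMe, −78 °C; then MeOH, aq NaOH
Reagents that add atoms: none
Why: Corey–Bakshi–Shibata reduction, in which the catalyst distinguishes the quaternary C2 side from the C4 methylene side and should deliver hydride to give the 3S alcohol; this is also the face opposite the C5 substituent, so the cis-3,5 relationship is set in a matched case.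

Step 10
Reactants: 16 (3S,5S)-2,2-dimethyl-5-[(2E,6E)-6-methyl-8-(triisopropylsilyloxy)octa-2,6-dien-2-yl]oxolan-3-ol
Product: 17 4-methoxybenzyl ether of 16: triisopropyl{[(2E,6E)-7-{(2S,4S)-4-[(4-methoxybenzyl)oxy]-5,5-dimethyloxolan-2-yl}-3-methylocta-2,6-dien-1-yl]oxy}silane
Conditions: NaH, 4-MeOC6H4CH2Cl, Bu4NI (cat.), DMF, 0 °C to rt
Reagents that add atoms: 4-methoxybenzyl chloride, COc1ccc(CCl)cc1
Why: Williamson etherification of the hindered secondary alkoxide should install an ether that tolerates fluoride, AlMe3 and acylation and is later removed by the same cerium oxidant that unmasks the quinone.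

Step 11
Reactants: 17 4-methoxybenzyl ether of 16
Product: 18 (2E,6E)-7-{(2S,4S)-4-[(4-methoxybenzyl)oxy]-5,5-dimethyloxolan-2-yl}-3-methylocta-2,6-dien-1-ol
Conditions: Bu4NF, THF, 0 °C to rt; then H2O
Reagents that add atoms: none
Why: Fluoride-mediated desilylation should free the primary allylic alcohol without affecting the benzyl-type ether.

Step 12
Reactants: 18 (2E,6E)-7-{(2S,4S)-4-[(4-methoxybenzyl)oxy]-5,5-dimethyloxolan-2-yl}-3-methylocta-2,6-dien-1-ol
Product: 19 (2E,6E)-7-{(2S,4S)-4-[(4-methoxybenzyl)oxy]-5,5-dimethyloxolan-2-yl}-3-methylocta-2,6-dienal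
Conditions: MnO2 (excess), CH2Cl2, rt
Reagents that add atoms: none
Why: MnO2 oxidation of the allylic alcohol should give the E-enal selectively.

Step 13
Reactants: 19 (2E,6E)-7-{(2S,4S)-4-[(4-methoxybenzyl)oxy]-5,5-dimethyloxolan-2-yl}-3-methylocta-2,6-dienal; 20 allenylboronic acid pinacol ester
Product: 21 (4S,5E,9E)-10-{(2S,4S)-4-[(4-methoxybenzyl)oxy]-5,5-dimethyloxolan-2-yl}-6-methylundeca-5,9-dien-1-yn-4-ol
Conditions: 20 (1.5 equiv), (S)-TRIP phosphoric acid (5 mol%; 3,3′-bis(2,4,6-triisopropylphenyl)-BINOL hydrogen phosphate), 4 Å MS, PhMe, −20 °C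
Reagents that add atoms: none
Why: Chiral phosphoric acid-catalysed propargylation of the enal with the allenylboronate (SE2′ addition through a closed six-membered transition state) should give the homopropargylic alcohol, the catalyst selecting the aldehyde face and thereby the new 4S centre (C5′ of the target).

Step 14
Reactants: 22 4-methoxy-2-methylphenol
Product: 23 2-hydroxy-5-methoxy-3-methylbenzaldehyde
Conditions: MgCl2, Et3N, (CH2O)n, MeCN, reflux
Reagents that add atoms: paraformaldehyde (as formaldehyde), C=O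
Why: Casnati–Skattebøl ortho-formylation through the magnesium phenoxide is specific for the one free ortho position.

Step 15
Reactants: 23 2-hydroxy-5-methoxy-3-methylbenzaldehyde
Product: 24 2,5-dimethoxy-3-methylbenzaldehyde
Conditions: MeI, K2CO3, DMF, rt
Reagents that add atoms: iodomethane, CI
Why: Williamson O-methylation of the phenol should be straightforward.

Step 16
Reactants: 24 2,5-dimethoxy-3-methylbenzaldehyde
Product: 25 (2,5-dimethoxy-3-methylphenyl)methanol
Conditions: NaBH4, MeOH, 0 °C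
Reagents that add atoms: none
Why: Hydride reduction of the aromatic aldehyde gives the benzylic alcohol.

Step 17
Reactants: 25 (2,5-dimethoxy-3-methylphenyl)methanol
Product: 26 1-(chloromethyl)-2,5-dimethoxy-3-methylbenzene
Conditions: SOCl2, CH2Cl2, 0 °C
Reagents that add atoms: thionyl chloride, ClS(Cl)=O
Why: Chlorination of the electron-rich benzylic alcohol through its chlorosulfite should be fast, and the chloride is used directly.

Step 18
Reactants: 21 (4S,5E,9E)-10-{(2S,4S)-4-[(4-methoxybenzyl)oxy]-5,5-dimethyloxolan-2-yl}-6-methylundeca-5,9-dien-1-yn-4-ol; 26 1-(chloromethyl)-2,5-dimethoxy-3-methylbenzene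
Product: 28 (2E,5S,6E,10E)-1-(2,5-dimethoxy-3-methylphenyl)-11-{(2S,4S)-4-[(4-methoxybenzyl)oxy]-5,5-dimethyloxolan-2-yl}-3,7-dimethyldodeca-2,6,10-trien-5-ol, via alkenyldimethylalane 27 (not isolated)
Conditions: AlMe3 (3.5 equiv), Cp2ZrCl2 (0.3 equiv), CH2Cl2, 0 °C to rt; then 26, Pd(PPh3)4 (5 mol%), THF, rt; cold dilute HCl work-up
Reagents that add atoms: trimethylaluminium, C[Al](C)C
Why: Negishi zirconium-catalysed carboalumination adds methyl and aluminium syn across the terminal alkyne (methyl to the internal carbon), and palladium-catalysed cross-coupling of the alkenylalane with the benzylic chloride proceeds with retention, so the E trisubstituted C2′=C3′ alkene is set while the carbinol is masked in situ as its aluminium alkoxide.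

Step 19
Reactants: 28 (2E,5S,6E,10E)-1-(2,5-dimethoxy-3-methylphenyl)-11-{(2S,4S)-4-[(4-methoxybenzyl)oxy]-5,5-dimethyloxolan-2-yl}-3,7-dimethyldodeca-2,6,10-trien-5-ol
Product: 29 (2E,5S,6E,10E)-1-(2,5-dimethoxy-3-methylphenyl)-11-{(2S,4S)-4-[(4-methoxybenzyl)oxy]-5,5-dimethyloxolan-2-yl}-3,7-dimethyldodeca-2,6,10-trien-5-yl acetate
Conditions: Ac2O, pyridine, DMAP (cat.), CH2Cl2, 0 °C to rt
Reagents that add atoms: acetic anhydride, CC(=O)OC(C)=O
Why: Standard acylation of the only free hydroxyl group.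

Step 20
Reactants: 29 (2E,5S,6E,10E)-1-(2,5-dimethoxy-3-methylphenyl)-11-{(2S,4S)-4-[(4-methoxybenzyl)oxy]-5,5-dimethyloxolan-2-yl}-3,7-dimethyldodeca-2,6,10-trien-5-yl acetate
Product: 30 (2E,5S,6E,10E)-11-[(2S,4S)-4-hydroxy-5,5-dimethyloxolan-2-yl]-3,7-dimethyl-1-(5-methyl-3,6-dioxocyclohexa-1,4-dien-1-yl)dodeca-2,6,10-trien-5-yl acetate
Conditions: (NH4)2Ce(NO3)6 (5 equiv), MeCN/H2O (4:1), 0 °C
Reagents that add atoms: water, O
Why: The cerium oxidant should effect both oxidative demethylation of the 1,4-dimethoxyarene to the quinone and oxidative cleavage of the 4-methoxybenzyl ether, and the allylic acetate, the alkenes and the oxolane are expected to tolerate the short, cold reaction.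

Step 21
Reactants: 30 (2E,5S,6E,10E)-11-[(2S,4S)-4-hydroxy-5,5-dimethyloxolan-2-yl]-3,7-dimethyl-1-(5-methyl-3,6-dioxocyclohexa-1,4-dien-1-yl)dodeca-2,6,10-trien-5-yl acetate
Product: 31 CNP0227918.2, (2E,5S,6E,10E)-1-(2,5-dihydroxy-3-methylphenyl)-11-[(2S,4S)-4-hydroxy-5,5-dimethyloxolan-2-yl]-3,7-dimethyldodeca-2,6,10-trien-5-yl acetate
Conditions: Na2S2O4, THF/H2O, rt, argon
Reagents that add atoms: none
Why: Dithionite reduction of the 1,4-benzoquinone to the hydroquinone under neutral conditions avoids acid-induced chroman formation.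

**Compound list**

1 | geraniol, (2E)-3,7-dimethylocta-2,6-dien-1-ol | OC/C=C(\C)CCC=C(C)C | starting material
2 | geranyl triisopropylsilyl ether | CC(C)[Si](C(C)C)(C(C)C)OC/C=C(\C)CCC=C(C)C | intermediate
3 | (2E,6E)-2,6-dimethyl-8-[(triisopropylsilyl)oxy]octa-2,6-dien-1-ol | CC(C)[Si](C(C)C)(C(C)C)OC/C=C(\C)CC/C=C(\C)CO | intermediate
4 | (2E,6E)-2,6-dimethyl-8-[(triisopropylsilyl)oxy]octa-2,6-dienal | CC(C)[Si](C(C)C)(C(C)C)OC/C=C(\C)CC/C=C(\C)C=O | intermediate
5 | methyltriphenylphosphonium bromide | C[P+](c1ccccc1)(c1ccccc1)c1ccccc1.[Br-] | starting material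
6 | triisopropyl{[(2E,6E)-3,7-dimethylnona-2,6,8-trien-1-yl]oxy}silane | CC(C)[Si](C(C)C)(C(C)C)OC/C=C(\C)CC/C=C(\C)C=C | intermediate
7 | dimethyl diazomalonate | COC(=O)C(=[N+]=[N-])C(=O)OC | starting material
8 | racemic dimethyl 2-[(2E,6E)-6-methyl-8-(triisopropylsilyloxy)octa-2,6-dien-2-yl]cyclopropane-1,1-dicarboxylate | CC(C)[Si](C(C)C)(C(C)C)OC/C=C(\C)CC/C=C(\C)C1CC1(C(=O)OC)C(=O)OC | intermediate
9 | acetone | CC(C)=O | starting material
10 | oxocarbenium malonate ion pair (O-alkylated acetone and malonate enolate, magnesium-bound) | CC(C)[Si](C(C)C)(C(C)C)OC/C=C(\C)CC/C=C(\C)[C@H](C[C-](C(=O)OC)C(=O)OC)[O+]=C(C)C | intermediate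
11 | dimethyl (5S)-2,2-dimethyl-5-[(2E,6E)-6-methyl-8-(triisopropylsilyloxy)octa-2,6-dien-2-yl]oxolane-3,3-dicarboxylate | CC(C)[Si](C(C)C)(C(C)C)OC/C=C(\C)CC/C=C(\C)[C@@H]1CC(C(=O)OC)(C(=O)OC)C(C)(C)O1 | intermediate
12 | (5S)-2,2-dimethyl-5-[(2E,6E)-6-methyl-8-(triisopropylsilyloxy)octa-2,6-dien-2-yl]oxolane-3,3-dicarboxylic acid | CC(C)[Si](C(C)C)(C(C)C)OC/C=C(\C)CC/C=C(\C)[C@@H]1CC(C(=O)O)(C(=O)O)C(C)(C)O1 | intermediate
13 | bis(acyl azide) of 12 | CC(C)[Si](C(C)C)(C(C)C)OC/C=C(\C)CC/C=C(\C)[C@@H]1CC(C(=O)N=[N+]=[N-])(C(=O)N=[N+]=[N-])C(C)(C)O1 | intermediate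
14 | geminal diisocyanate, (5S)-3,3-diisocyanato-2,2-dimethyl-5-[(2E,6E)-6-methyl-8-(triisopropylsilyloxy)octa-2,6-dien-2-yl]oxolane | CC(C)[Si](C(C)C)(C(C)C)OC/C=C(\C)CC/C=C(\C)[C@@H]1CC(N=C=O)(N=C=O)C(C)(C)O1 | intermediate
15 | (5S)-2,2-dimethyl-5-[(2E,6E)-6-methyl-8-(triisopropylsilyloxy)octa-2,6-dien-2-yl]oxolan-3-one | CC(C)[Si](C(C)C)(C(C)C)OC/C=C(\C)CC/C=C(\C)[C@@H]1CC(=O)C(C)(C)O1 | intermediate
16 | (3S,5S)-2,2-dimethyl-5-[(2E,6E)-6-methyl-8-(triisopropylsilyloxy)octa-2,6-dien-2-yl]oxolan-3-ol | CC(C)[Si](C(C)C)(C(C)C)OC/C=C(\C)CC/C=C(\C)[C@@H]1C[C@H](O)C(C)(C)O1 | intermediate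
17 | 4-methoxybenzyl ether of 16 | CC(C)[Si](C(C)C)(C(C)C)OC/C=C(\C)CC/C=C(\C)[C@@H]1C[C@H](OCc2ccc(OC)cc2)C(C)(C)O1 | intermediate
18 | (2E,6E)-7-{(2S,4S)-4-[(4-methoxybenzyl)oxy]-5,5-dimethyloxolan-2-yl}-3-methylocta-2,6-dien-1-ol | OC/C=C(\C)CC/C=C(\C)[C@@H]1C[C@H](OCc2ccc(OC)cc2)C(C)(C)O1 | intermediate
19 | (2E,6E)-7-{(2S,4S)-4-[(4-methoxybenzyl)oxy]-5,5-dimethyloxolan-2-yl}-3-methylocta-2,6-dienal | O=C/C=C(\C)CC/C=C(\C)[C@@H]1C[C@H](OCc2ccc(OC)cc2)C(C)(C)O1 | intermediate
20 | allenylboronic acid pinacol ester | C=C=CB1OC(C)(C)C(C)(C)O1 | starting material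
21 | (4S,5E,9E)-10-{(2S,4S)-4-[(4-methoxybenzyl)oxy]-5,5-dimethyloxolan-2-yl}-6-methylundeca-5,9-dien-1-yn-4-ol | C#CC[C@H](O)/C=C(\C)CC/C=C(\C)[C@@H]1C[C@H](OCc2ccc(OC)cc2)C(C)(C)O1 | intermediate
22 | 4-methoxy-2-methylphenol | COc1ccc(O)c(C)c1 | starting material
23 | 2-hydroxy-5-methoxy-3-methylbenzaldehyde | COc1cc(C)c(O)c(C=O)c1 | intermediate
24 | 2,5-dimethoxy-3-methylbenzaldehyde | COc1cc(C)c(OC)c(C=O)c1 | intermediate
25 | (2,5-dimethoxy-3-methylphenyl)methanol | COc1cc(C)c(OC)c(CO)c1 | intermediate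
26 | 1-(chloromethyl)-2,5-dimethoxy-3-methylbenzene | COc1cc(C)c(OC)c(CCl)c1 | intermediate
27 | alkenyldimethylalane (E-alkenyl–AlMe2 with the carbinol as its dimethylaluminium alkoxide) | C[Al](C)/C=C(\C)C[C@H](O[Al](C)C)/C=C(\C)CC/C=C(\C)[C@@H]1C[C@H](OCc2ccc(OC)cc2)C(C)(C)O1 | intermediate
28 | (2E,5S,6E,10E)-1-(2,5-dimethoxy-3-methylphenyl)-11-{(2S,4S)-4-[(4-methoxybenzyl)oxy]-5,5-dimethyloxolan-2-yl}-3,7-dimethyldodeca-2,6,10-trien-5-ol | COc1cc(C)c(OC)c(C/C=C(\C)C[C@H](O)/C=C(\C)CC/C=C(\C)[C@@H]2C[C@H](OCc3ccc(OC)cc3)C(C)(C)O2)c1 | intermediate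
29 | acetate of 28 | COc1cc(C)c(OC)c(C/C=C(\C)C[C@H](OC(C)=O)/C=C(\C)CC/C=C(\C)[C@@H]2C[C@H](OCc3ccc(OC)cc3)C(C)(C)O2)c1 | intermediate
30 | (2E,5S,6E,10E)-11-[(2S,4S)-4-hydroxy-5,5-dimethyloxolan-2-yl]-3,7-dimethyl-1-(5-methyl-3,6-dioxocyclohexa-1,4-dien-1-yl)dodeca-2,6,10-trien-5-yl acetate | CC1=CC(=O)C=C(C/C=C(\C)C[C@H](OC(C)=O)/C=C(\C)CC/C=C(\C)[C@@H]2C[C@H](O)C(C)(C)O2)C1=O | intermediate
31 | CNP0227918.2, (2E,5S,6E,10E)-1-(2,5-dihydroxy-3-methylphenyl)-11-[(2S,4S)-4-hydroxy-5,5-dimethyloxolan-2-yl]-3,7-dimethyldodeca-2,6,10-trien-5-yl acetate | CC(=O)O[C@H](/C=C(\C)CC/C=C(\C)[C@@H]1C[C@H](O)C(C)(C)O1)C/C(C)=C/Cc1cc(O)cc(C)c1O | target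

**Count and risks**

Total steps: 21. Longest linear sequence: 17 (steps 1–13 and 18–21; steps 14–17 make the arene fragment).

Steps most likely to fail:

1. Step 6 (Proposed new method). Enantiocontrol may be lost if the slow-reacting cyclopropane enantiomer does not racemise fast enough or if an uncatalysed, iodide-mediated pathway competes; the product could also erode by reversible ionisation of the allylic C5–O1 bond under the Lewis acid. Fallback, from 8 back to 11: annulation of racemic 8 with acetone under an achiral Lewis acid (Sn(OTf)2, 10 mol%, CH2Cl2, rt), the established non-asymmetric annulation of donor–acceptor cyclopropanes with carbonyl compounds, would give racemic diester F1. The enantiomers would then be separated by preparative chromatography on a chiral stationary phase: the 5S enantiomer is 11 and the 5R enantiomer F2 is set aside.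

2. Step 8. The hindered geminal diacid may form the second acyl azide sluggishly, and the first isocyanate may be intercepted by the neighbouring carboxyl group (cyclic N-carboxyanhydride), diverting material to an amino acid instead of the ketone. Fallback, from 11 back to 15: Krapcho dealkoxycarbonylation (LiCl, wet DMSO, 140 °C) would give monoester F3 as a mixture of C3 epimers. Enolate hydroxylation (KN(SiMe3)2, then 2-(phenylsulfonyl)-3-phenyloxaziridine, THF, −78 °C) would give hydroxy ester F4. LiAlH4 reduction would give diol F5, and NaIO4 glycol cleavage (THF/H2O) would return ketone 15.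

3. Step 18. Transfer of the alkenyl group from aluminium to palladium may be slow in the presence of the aluminium alkoxide and the Lewis-basic ethers, so that protodealumination and homocoupling of the benzylic chloride compete; prolonged exposure to AlMe3 may also ionise the allylic oxolane ether. Fallback, from 21 back to 28: the same carboalumination quenched with I2 (−30 °C) would give vinyl iodide F6, isolated. Separately, 26 with zinc dust and LiCl in THF would give benzylzinc chloride F7. Negishi coupling of F6 with excess F7 (Pd(PPh3)4, THF, rt) would return 28, reversing the polarity of the coupling partners.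

Further compounds
F1 | step 6 | racemic dimethyl 2,2-dimethyl-5-[(2E,6E)-6-methyl-8-(triisopropylsilyloxy)octa-2,6-dien-2-yl]oxolane-3,3-dicarboxylate | CC(C)[Si](C(C)C)(C(C)C)OC/C=C(\C)CC/C=C(\C)C1CC(C(=O)OC)(C(=O)OC)C(C)(C)O1
F2 | step 6 | dimethyl (5R)-2,2-dimethyl-5-[(2E,6E)-6-methyl-8-(triisopropylsilyloxy)octa-2,6-dien-2-yl]oxolane-3,3-dicarboxylate | CC(C)[Si](C(C)C)(C(C)C)OC/C=C(\C)CC/C=C(\C)[C@H]1CC(C(=O)OC)(C(=O)OC)C(C)(C)O1
F3 | step 8 | methyl (5S)-2,2-dimethyl-5-[(2E,6E)-6-methyl-8-(triisopropylsilyloxy)octa-2,6-dien-2-yl]oxolane-3-carboxylate (C3 epimers) | CC(C)[Si](C(C)C)(C(C)C)OC/C=C(\C)CC/C=C(\C)[C@@H]1CC(C(=O)OC)C(C)(C)O1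
F4 | step 8 | methyl (5S)-3-hydroxy-2,2-dimethyl-5-[(2E,6E)-6-methyl-8-(triisopropylsilyloxy)octa-2,6-dien-2-yl]oxolane-3-carboxylate (C3 epimers) | CC(C)[Si](C(C)C)(C(C)C)OC/C=C(\C)CC/C=C(\C)[C@@H]1CC(O)(C(=O)OC)C(C)(C)O1
F5 | step 8 | (5S)-3-(hydroxymethyl)-2,2-dimethyl-5-[(2E,6E)-6-methyl-8-(triisopropylsilyloxy)octa-2,6-dien-2-yl]oxolan-3-ol (C3 epimers) | CC(C)[Si](C(C)C)(C(C)C)OC/C=C(\C)CC/C=C(\C)[C@@H]1CC(O)(CO)C(C)(C)O1
F6 | step 18 | (1E,4S,5E,9E)-1-iodo-10-{(2S,4S)-4-[(4-methoxybenzyl)oxy]-5,5-dimethyloxolan-2-yl}-2,6-dimethylundeca-1,5,9-trien-4-ol | I/C=C(\C)C[C@H](O)/C=C(\C)CC/C=C(\C)[C@@H]1C[C@H](OCc2ccc(OC)cc2)C(C)(C)O1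
F7 | step 18 | (2,5-dimethoxy-3-methylbenzyl)zinc chloride | COc1cc(C)c(OC)c(C[Zn]Cl)c1
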